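The amounts put the question: 0.29 M of electrophile against 0.580 M of nucleophile, and I had to decide whether to leave that charge for 40 min or raise the nucleophile.

| flask | electrophile | nucleophile | free base | remark | time |
|---|---|---|---|---|---|
| red | 0.41 M | 0.58 M | 0.087 M | run made earlier |  |
| blue | 0.64 M | 0.58 M | 0.087 M | run made earlier |  |
| flask | 0.29 M | 0.580 M | 0.0870 M |  | 40 min |

| run | time / min | electrophile / % | target / % |
|---|---|---|---|
| red | 2.00 | 73 | 16 |
| red | 3.00 | 64 | 22 |
| red | 5.00 | 51 | 23 |
| red | 8.00 | 43 | 19 |
| red | 15.0 | 30 | 12 |
| red | 25.0 | 21 | 5 |
| blue | 2.00 | 77 | 16 |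
| blue | 3.00 | 68 | 18 |
| blue | 5.00 | 58 | 17 |
| blue | 8.00 | 47 | 16 |
| blue | 15.0 | 38 | 4 |
| blue | 25.0 | 33 | 2 |

(readings scatter by 1.5 percentage points)

1. part of the electrophile that has reacted at 40 min
2. share of the unused nucleophile that is free and not bound as protonated nucleophile, at 40 min

- what has gone from electrophile into another species counts as reacted, even if it can come back
- the earlier runs do not show how much of nucleophile is bound; that part of a forecast is a guess

I assumed that each electrophile consumed costs two nucleophile, one in the reaction and one bound as protonated nucleophile. So I reckoned with the allowance w, the fraction of the electrophile charge that the nucleophile can serve at two apiece, 1.00 in this flask. At that allowance the free nucleophile, as a fraction of its charge, equals f, the fraction of electrophile left. The first red reading, at the same nucleophile charge, gives a pseudo-first-order rate a of 0.157 min⁻¹, and the rate a·f² integrates to an inverse of f climbing straight from one with slope a. On that reckoning the flask keeps 13.7%, so 86.3% has reacted. With x reacted, the free share is (w − x)/(w − x/2), here 24.1%. But the blue run had lost 67.0% by 25.0 min, more than its allowance of 45.3%, so either some electrophile leaves without paying or the price is lower, and I took my figures as low. I kept the charge and chose to watch the free nucleophile.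

The forecast gave 91% (85% to 96%) reacted and 43% free (25% to 60%), adding “This share is a guess”. My fraction reacted lay below its value, and my share below its range.

The flask gave 91.8% reacted and 36.6% free.

    electrophile + nucleophile → acid set free + target (k = 0.00440 M⁻¹ s⁻¹)
    acid set free + target → side product (k = 0.00140 M⁻¹ s⁻¹)
    nucleophile + acid set free ⇌ protonated nucleophile, settled at all times (K = 7100 M⁻¹)
    electrophile ⇌ dormant form (K = 1.10, k = 4.30 × 10⁻⁴ s⁻¹)
    acid set free + free base ⇌ salt of the base (K = 3.00 × 10⁵ M⁻¹, k = 0.0830 M⁻¹ s⁻¹)
    target → over-reaction product (k = 0.00290 s⁻¹)

In the flask, target and over-reaction product together held 78.1% of the charge, and dormant form held 13.7%. Taking that 78.1% as the fraction that paid, the allowance gives 35.9% free. A neighbouring flask, charged with 0.99 M of nucleophile, has an allowance of 1.71. Its target and over-reaction product came to 92.6%, so the same reckoning gives 62.8%, and that flask held 63.0% free, with 1.23% of its electrophile left.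

(The runs are simulated with made-up constants, and the scatter is random.)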